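**Plan**

- Retrosynthesis (carotenoid numbering, primed atoms = ε half): cut C11=C12 and C11'=C12' (two Wittig bonds) to an acetylenic C15 phosphonium salt, the C10 trienedial and an ε C15 phosphonium salt. Then cut C6–C7 (sp2–sp, Sonogashira) in the first salt, C9'/C10' and C7'=C8' (vinyl addition, Horner–Wadsworth–Emmons) in the second, and last C1'–C2' of the ε ring.
- Enabling feature: in the ε ring the quaternary C1'(CH3)2 is β to the exocyclic C7' through the stereogenic, doubly allylic C6'–H, and C2' is homoallylic to the C4'=C5' alkene. With C7' as an ester this is the retron of a 6-endo conjugate addition of a C2' radical to C1' of an isopropylidene dienoate, ended by hydrogen-atom delivery to C6'.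
- Forward: Birch reduction and ozonolysis of 3-methylanisole give the (Z)-alkene tether; aldol and elimination install the isopropylidene enoate; a flavin ene-reductase under light closes the ε ring (the only ring made; the hydroxylated ring is bought). Chain extension gives (R)-α-ionone and the ε C15 salt, which is joined to the C10 dialdehyde; the acetylenic C15 salt is joined last.
- Stereochemistry: C6' (R) from enzyme-controlled hydrogen-atom transfer in the ring closure; C3 (R) from (4R,6R)-actinol; the (Z)-tether alkene from the ring of the Birch diene; the (E)-alkenes from Horner–Wadsworth–Emmons, allylic transposition, the (E)-enynol and the Wittig steps.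

Key step: step 7

Remark: (4R,6R)-actinol, the C10 trienedial and (E)-3-methylpent-2-en-4-yn-1-ol are treated as purchasable carotenoid intermediates.

**Route**

Step 1
Reactants: 1 3-methylanisole
Product: 2 1-methoxy-5-methylcyclohexa-1,4-diene
Conditions: Li, NH3 (l), t-BuOH, THF, −78 → −33 °C; NH4Cl
Reagents that add atoms: none
Why: Birch reduction leaves both donor-bearing carbons on the two isolated double bonds, and the ring of this 1,4-diene fixes the cis relation later needed between C3' and C6'.

Step 2
Reactants: 2 1-methoxy-5-methylcyclohexa-1,4-diene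
Product: 4 methyl (3Z)-6-hydroxy-3-methylhex-3-enoate, via aldehyde ester 3 (not isolated)
Conditions: O3 (1 equiv), CH2Cl2/MeOH, −78 °C; Me2S; then NaBH4, 0 °C
Reagents that add atoms: ozone, O=[O+][O-]
Why: Selective ozonolysis of the electron-rich enol ether alkene turns the methoxy carbon into the methyl ester and its neighbour into an aldehyde that NaBH4 reduces in the same flask, so the ring-derived (Z) geometry is carried into the open chain.

Step 3
Reactants: 4 methyl (3Z)-6-hydroxy-3-methylhex-3-enoate
Product: 5 methyl (3Z)-6-chloro-3-methylhex-3-enoate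
Conditions: SOCl2, pyridine, CH2Cl2, 0 °C → rt
Reagents that add atoms: thionyl chloride, O=S(Cl)Cl
Why: Chlorodehydroxylation through the chlorosulfite (SN2) gives a primary chloride that should survive the enolate chemistry and can be exchanged for iodide later.

Step 4
Reactants: 5 methyl (3Z)-6-chloro-3-methylhex-3-enoate
Product: 8 methyl (3Z)-2-[2-(acetyloxy)propan-2-yl]-6-chloro-3-methylhex-3-enoate (racemic at C2), via lithium dienolate 6 (not isolated), via lithium aldolate 7 (not isolated)
Conditions: LiN(iPr)2 (LDA), THF, −78 °C; acetone; then Ac2O, −78 → 0 °C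
Reagents that add atoms: acetone, CC(C)=O; acetic anhydride, CC(=O)OC(C)=O
Why: Kinetic aldol addition of the lithium dienolate through its α-carbon to acetone, with O-acetylation of the tertiary aldolate in the flask to stop retro-aldol cleavage; at −78 °C the primary chloride should not be displaced.

Step 5
Reactants: 8 methyl (3Z)-2-[2-(acetyloxy)propan-2-yl]-6-chloro-3-methylhex-3-enoate
Product: 9 methyl (3Z)-6-chloro-3-methyl-2-(propan-2-ylidene)hex-3-enoate
Conditions: DBU, toluene, rt
Reagents that add atoms: none
Why: E1cB elimination of acetate through the doubly activated α-C–H can place the new alkene only between the α-carbon and the tertiary carbon, which gives the isopropylidene enoate and leaves the (Z)-alkene alone.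

Step 6
Reactants: 9 methyl (3Z)-6-chloro-3-methyl-2-(propan-2-ylidene)hex-3-enoate
Product: 10 methyl (3Z)-6-iodo-3-methyl-2-(propan-2-ylidene)hex-3-enoate
Conditions: NaI, 2-butanone, 80 °C, dark
Reagents that add atoms: sodium iodide, [Na+].[I-]
Why: Finkelstein halide exchange (SN2), driven by precipitation of NaCl, gives the primary iodide needed for light-induced C–I cleavage.

Step 7
Reactants: 10 methyl (3Z)-6-iodo-3-methyl-2-(propan-2-ylidene)hex-3-enoate
Product: 11 methyl (1R)-2,6,6-trimethylcyclohex-2-ene-1-carboxylate [(R)-methyl α-cyclogeranate]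
Conditions: flavin-dependent ene-reductase (old yellow enzyme family, (R)-selective member of a panel), NADP+ (cat.), glucose dehydrogenase, D-glucose, KPi buffer pH 8/DMSO 9:1, cyan LEDs (ca. 500 nm), 25 °C, anaerobic
Reagents that add atoms: none
Why: Proposed new method: the substrate should bind in the active site through hydrogen bonds to its ester carbonyl, and visible-light excitation of the charge-transfer complex between the reduced flavin and the C–I bond should cleave it to the primary radical at C2', iodide and the flavin semiquinone. This radical should close the ε ring by 6-endo-trig Giese addition to C1', the β-carbon of the isopropylidene enoate, which makes the quaternary centre and leaves a radical at C6' that is stabilised by the ester and by the C4'=C5' alkene. Hydrogen-atom transfer from N5–H of the semiquinone to one face of C6' should then set the (R) centre, the protein pocket being the controlling element, and the enzyme is picked from a panel for this sense. The closest known reaction type is the photoenzymatic reductive cyclisation of alkyl iodides onto α,β-unsaturated carbonyl compounds by ene-reductases with enantioselective hydrogen-atom transfer, which is known for exo closures onto unhindered alkene carbons. The step needs 6-endo over 5-exo closure, which the polarity of the enoate (nucleophilic radical to the β-carbon) and the (Z)-alkene of the tether should secure, and it needs hydrogen delivery to C6' and not to C4', which the carbonyl anchor next to the flavin should secure and which keeps the alkene out of conjugation. The 3-exo closure of the homoallyl radical onto C4' is reversible and should only return the same radical.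

Step 8
Reactants: 11 methyl (1R)-2,6,6-trimethylcyclohex-2-ene-1-carboxylate
Product: 12 [(1R)-2,6,6-trimethylcyclohex-2-en-1-yl]methanol [(R)-α-cyclogeraniol]
Conditions: LiAlH4, Et2O, 0 °C
Reagents that add atoms: none
Why: Hydride reduction of the hindered ester to the primary alcohol is faster than enolisation, so C6' should keep its configuration.

Step 9
Reactants: 12 [(1R)-2,6,6-trimethylcyclohex-2-en-1-yl]methanol
Product: 13 (1R)-2,6,6-trimethylcyclohex-2-ene-1-carbaldehyde [(R)-α-cyclocitral]
Conditions: Dess–Martin periodinane, CH2Cl2, 0 °C → rt; used at once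
Reagents that add atoms: none
Why: Dess–Martin oxidation works without base, so the α-stereocentre should not enolise and the ring alkene should not move into conjugation.

Step 10
Reactants: 13 (1R)-2,6,6-trimethylcyclohex-2-ene-1-carbaldehyde
Product: 14 (3E)-4-[(1R)-2,6,6-trimethylcyclohex-2-en-1-yl]but-3-en-2-one [(R)-α-ionone]
Conditions: diethyl (2-oxopropyl)phosphonate, LiCl, iPr2NEt, MeCN, 0 °C → rt
Reagents that add atoms: diethyl (2-oxopropyl)phosphonate, CCOP(=O)(CC(C)=O)OCC
Why: Horner–Wadsworth–Emmons olefination under Masamune–Roush conditions should give the (E)-enone, and the weak amine base with LiCl limits enolisation of the α-branched aldehyde.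

Step 11
Reactants: 14 (3E)-4-[(1R)-2,6,6-trimethylcyclohex-2-en-1-yl]but-3-en-2-one
Product: 15 (1E)-3-methyl-1-[(1R)-2,6,6-trimethylcyclohex-2-en-1-yl]penta-1,4-dien-3-ol (both C3 epimers)
Conditions: CH2=CHMgBr, THF, −20 → 0 °C; NH4Cl
Reagents that add atoms: vinylmagnesium bromide, C=C[Mg]Br
Why: Grignard 1,2-addition to the enone carbonyl; the new carbinol centre forms without control and is erased in the next step.

Step 12
Reactants: 15 (1E)-3-methyl-1-[(1R)-2,6,6-trimethylcyclohex-2-en-1-yl]penta-1,4-dien-3-ol
Product: 16 [(2E,4E)-3-methyl-5-[(1R)-2,6,6-trimethylcyclohex-2-en-1-yl]penta-2,4-dien-1-yl]triphenylphosphonium bromide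
Conditions: PPh3·HBr, MeOH, rt
Reagents that add atoms: triphenylphosphine hydrobromide, [Br-].[PH+](c1ccccc1)(c1ccccc1)c1ccccc1
Why: Acid ionisation of the tertiary bis-allylic alcohol and capture of the pentadienyl cation by PPh3 at the primary terminus (allylic transposition) is the standard Wittig-salt formation and should give the (2E,4E) salt without touching C6'.

Step 13
Reactants: 16 [(2E,4E)-3-methyl-5-[(1R)-2,6,6-trimethylcyclohex-2-en-1-yl]penta-2,4-dien-1-yl]triphenylphosphonium bromide; 17 (2E,4E,6E)-2,7-dimethylocta-2,4,6-trienedial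
Product: 19 (2E,4E,6E,8E,10E,12E)-2,7,11-trimethyl-13-[(1R)-2,6,6-trimethylcyclohex-2-en-1-yl]trideca-2,4,6,8,10,12-hexaenal, via phosphorus ylide 18 (not isolated)
Conditions: 17 (2 equiv), NaOMe, MeOH/CH2Cl2, 0 °C → rt; then heptane, 80 °C, dark
Reagents that add atoms: none
Why: Wittig olefination with excess dialdehyde should stop at mono-condensation and forms C11'=C12'; the (Z) fraction at the new disubstituted alkene should revert to (E) on warming.

Step 14
Reactants: 20 (4R,6R)-4-hydroxy-2,2,6-trimethylcyclohexan-1-one (actinol)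
Product: 21 (4R,6R)-2,2,6-trimethyl-4-[(triethylsilyl)oxy]cyclohexan-1-one
Conditions: Et3SiCl, imidazole, DMF, 0 °C → rt
Reagents that add atoms: chlorotriethylsilane, CC[Si](Cl)(CC)CC
Why: Silylation of the secondary alcohol protects it against the strong base and triflating agent of the next step.

Step 15
Reactants: 21 (4R,6R)-2,2,6-trimethyl-4-[(triethylsilyl)oxy]cyclohexan-1-one
Product: 23 (4R)-2,6,6-trimethyl-4-[(triethylsilyl)oxy]cyclohex-1-en-1-yl trifluoromethanesulfonate, via lithium enolate 22 (not isolated)
Conditions: LiN(iPr)2 (LDA), THF, −78 → 0 °C; PhNTf2, 0 °C → rt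
Reagents that add atoms: N-phenylbis(trifluoromethanesulfonimide), FC(F)(F)S(=O)(=O)N(c1ccccc1)S(=O)(=O)C(F)(F)F
Why: Only the methine α-carbon can be deprotonated (the other α-carbon is quaternary), so O-triflation of the single tetrasubstituted enolate gives one enol triflate and leaves the carbinol centre untouched.

Step 16
Reactants: 23 (4R)-2,6,6-trimethyl-4-[(triethylsilyl)oxy]cyclohex-1-en-1-yl trifluoromethanesulfonate; 24 (2E)-3-methylpent-2-en-4-yn-1-ol
Product: 25 (2E)-3-methyl-5-{(4R)-2,6,6-trimethyl-4-[(triethylsilyl)oxy]cyclohex-1-en-1-yl}pent-2-en-4-yn-1-ol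
Conditions: Pd(PPh3)4 (cat.), CuI (cat.), Et3N, DMF, rt → 50 °C
Reagents that add atoms: none
Why: Sonogashira coupling of the alkenyl triflate with the terminal alkyne forms the C6–C7 bond and keeps the (E) geometry of the enynol.

Step 17
Reactants: 25 (2E)-3-methyl-5-{(4R)-2,6,6-trimethyl-4-[(triethylsilyl)oxy]cyclohex-1-en-1-yl}pent-2-en-4-yn-1-ol
Product: 26 [(2E)-5-[(4R)-4-hydroxy-2,6,6-trimethylcyclohex-1-en-1-yl]-3-methylpent-2-en-4-yn-1-yl]triphenylphosphonium bromide
Conditions: PPh3·HBr, MeOH, rt
Reagents that add atoms: triphenylphosphine hydrobromide, [Br-].[PH+](c1ccccc1)(c1ccccc1)c1ccccc1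
Why: Wittig-salt formation at the primary allylic alcohol, while the acidic methanol removes the triethylsilyl ether in the same flask; the homoallylic ring hydroxyl is not ionised.

Step 18
Reactants: 26 [(2E)-5-[(4R)-4-hydroxy-2,6,6-trimethylcyclohex-1-en-1-yl]-3-methylpent-2-en-4-yn-1-yl]triphenylphosphonium bromide; 19 (2E,4E,6E,8E,10E,12E)-2,7,11-trimethyl-13-[(1R)-2,6,6-trimethylcyclohex-2-en-1-yl]trideca-2,4,6,8,10,12-hexaenal
Product: 28 (3R,6'R)-7,8-didehydro-β,ε-caroten-3-ol, via phosphorus ylide 27 (not isolated)
Conditions: NaOMe, MeOH/CH2Cl2, 0 °C → rt, dark, argon; all-E isomer collected by crystallisation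
Reagents that add atoms: none
Why: Wittig olefination forms C11=C12 in the presence of the free hydroxyl; the (E) geometry at C9=C10 comes from the enynol, and the acetylenic half is joined last so that it meets no equilibrating conditions.

**Compound list**

1 | 3-methylanisole | COc1cccc(C)c1 | starting material
2 | 1-methoxy-5-methylcyclohexa-1,4-diene | COC1=CCC=C(C)C1 | intermediate
3 | methyl (3Z)-3-methyl-6-oxohex-3-enoate | COC(=O)C/C(C)=C\CC=O | intermediate
4 | methyl (3Z)-6-hydroxy-3-methylhex-3-enoate | COC(=O)C/C(C)=C\CCO | intermediate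
5 | methyl (3Z)-6-chloro-3-methylhex-3-enoate | COC(=O)C/C(C)=C\CCCl | intermediate
6 | lithium dienolate of 5 | [Li+].COC([O-])=C/C(C)=C\CCCl | intermediate
7 | lithium aldolate, lithium 2-[(3Z)-6-chloro-1-methoxy-3-methyl-1-oxohex-3-en-2-yl]propan-2-olate | [Li+].COC(=O)C(C(C)(C)[O-])/C(C)=C\CCCl | intermediate
8 | methyl (3Z)-2-[2-(acetyloxy)propan-2-yl]-6-chloro-3-methylhex-3-enoate (racemic) | COC(=O)C(C(C)(C)OC(C)=O)/C(C)=C\CCCl | intermediate
9 | methyl (3Z)-6-chloro-3-methyl-2-(propan-2-ylidene)hex-3-enoate | COC(=O)C(=C(C)C)/C(C)=C\CCCl | intermediate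
10 | methyl (3Z)-6-iodo-3-methyl-2-(propan-2-ylidene)hex-3-enoate | COC(=O)C(=C(C)C)/C(C)=C\CCI | intermediate
11 | methyl (1R)-2,6,6-trimethylcyclohex-2-ene-1-carboxylate | CC1=CCCC(C)(C)[C@H]1C(=O)OC | intermediate
12 | [(1R)-2,6,6-trimethylcyclohex-2-en-1-yl]methanol | CC1=CCCC(C)(C)[C@H]1CO | intermediate
13 | (1R)-2,6,6-trimethylcyclohex-2-ene-1-carbaldehyde | CC1=CCCC(C)(C)[C@H]1C=O | intermediate
14 | (3E)-4-[(1R)-2,6,6-trimethylcyclohex-2-en-1-yl]but-3-en-2-one | CC1=CCCC(C)(C)[C@H]1/C=C/C(C)=O | intermediate
15 | (1E)-3-methyl-1-[(1R)-2,6,6-trimethylcyclohex-2-en-1-yl]penta-1,4-dien-3-ol | CC1=CCCC(C)(C)[C@H]1/C=C/C(C)(O)C=C | intermediate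
16 | [(2E,4E)-3-methyl-5-[(1R)-2,6,6-trimethylcyclohex-2-en-1-yl]penta-2,4-dien-1-yl]triphenylphosphonium bromide | [Br-].CC1=CCCC(C)(C)[C@H]1/C=C/C(C)=C/C[P+](c1ccccc1)(c1ccccc1)c1ccccc1 | intermediate
17 | (2E,4E,6E)-2,7-dimethylocta-2,4,6-trienedial | O=C/C(C)=C/C=C/C=C(C)/C=O | starting material
18 | [(2E,4E)-3-methyl-5-[(1R)-2,6,6-trimethylcyclohex-2-en-1-yl]penta-2,4-dien-1-ylidene]triphenyl-λ5-phosphane | CC1=CCCC(C)(C)[C@H]1/C=C/C(C)=C/C=P(c1ccccc1)(c1ccccc1)c1ccccc1 | intermediate
19 | (2E,4E,6E,8E,10E,12E)-2,7,11-trimethyl-13-[(1R)-2,6,6-trimethylcyclohex-2-en-1-yl]trideca-2,4,6,8,10,12-hexaenal | CC1=CCCC(C)(C)[C@H]1/C=C/C(C)=C/C=C/C(C)=C/C=C/C=C(C)/C=O | intermediate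
20 | (4R,6R)-4-hydroxy-2,2,6-trimethylcyclohexan-1-one | O=C1[C@H](C)C[C@@H](O)CC1(C)C | starting material
21 | (4R,6R)-2,2,6-trimethyl-4-[(triethylsilyl)oxy]cyclohexan-1-one | O=C1[C@H](C)C[C@@H](O[Si](CC)(CC)CC)CC1(C)C | intermediate
22 | lithium (4R)-2,6,6-trimethyl-4-[(triethylsilyl)oxy]cyclohex-1-en-1-olate | [Li+].[O-]C1=C(C)C[C@@H](O[Si](CC)(CC)CC)CC1(C)C | intermediate
23 | (4R)-2,6,6-trimethyl-4-[(triethylsilyl)oxy]cyclohex-1-en-1-yl trifluoromethanesulfonate | FC(F)(F)S(=O)(=O)OC1=C(C)C[C@@H](O[Si](CC)(CC)CC)CC1(C)C | intermediate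
24 | (2E)-3-methylpent-2-en-4-yn-1-ol | OC/C=C(\C)C#C | starting material
25 | (2E)-3-methyl-5-{(4R)-2,6,6-trimethyl-4-[(triethylsilyl)oxy]cyclohex-1-en-1-yl}pent-2-en-4-yn-1-ol | OC/C=C(\C)C#CC1=C(C)C[C@@H](O[Si](CC)(CC)CC)CC1(C)C | intermediate
26 | [(2E)-5-[(4R)-4-hydroxy-2,6,6-trimethylcyclohex-1-en-1-yl]-3-methylpent-2-en-4-yn-1-yl]triphenylphosphonium bromide | [Br-].c1ccccc1[P+](c1ccccc1)(c1ccccc1)C/C=C(\C)C#CC1=C(C)C[C@@H](O)CC1(C)C | intermediate
27 | [(2E)-5-[(4R)-4-hydroxy-2,6,6-trimethylcyclohex-1-en-1-yl]-3-methylpent-2-en-4-yn-1-ylidene]triphenyl-λ5-phosphane | c1ccccc1P(c1ccccc1)(c1ccccc1)=C/C=C(\C)C#CC1=C(C)C[C@@H](O)CC1(C)C | intermediate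
28 | (3R,6'R)-7,8-didehydro-β,ε-caroten-3-ol | CC1=CCCC(C)(C)[C@H]1/C=C/C(C)=C/C=C/C(C)=C/C=C/C=C(C)/C=C/C=C(\C)C#CC1=C(C)C[C@@H](O)CC1(C)C | target

**Count**

Total steps: 18. Longest linear sequence: 14 steps (steps 1–13, then step 18).

**Steps most likely to fail**

1. Step 7. The open-chain primary radical, or the cyclopropylcarbinyl radical from its reversible 3-exo closure, may be reduced before the slow 6-endo attack on the fully substituted C1'. Hydrogen-atom transfer may also show poor facial selectivity or go to C4'. The fallback uses known chemistry, sets out from 10 and comes back at 12.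
   - SmI2/HMPA/t-BuOH in THF (−78 → 0 °C) should effect the reductive intramolecular conjugate addition of the iodide to the enoate, with kinetic α-protonation of the samarium dienolate, to give racemic methyl 2,6,6-trimethylcyclohex-2-ene-1-carboxylate F1.
   - KOH in aqueous methanol at reflux should give racemic 2,6,6-trimethylcyclohex-2-ene-1-carboxylic acid F2.
   - Crystallisation with (R)-1-phenylethylamine should give (1R)-1-phenylethan-1-aminium (1R)-2,6,6-trimethylcyclohex-2-ene-1-carboxylate F3; the antipode of the amine is taken if the salt pairing proves opposite.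
   - Aqueous HCl should free (1R)-2,6,6-trimethylcyclohex-2-ene-1-carboxylic acid F4, and LiAlH4 in Et2O should reduce it to 12.

2. Step 4. The congested lithium aldolate may revert by retro-aldol cleavage before O-acetylation, the dienolate may attack through its γ-carbon, or it may displace the chloride internally. The fallback replaces the reversible aldol by an irreversible acylation and a methyl transfer; it sets out from 5 and comes back at 9, so that 8 and step 5 are bypassed.
   - Dienolate 6 (LiN(iPr)2, 2 equiv, THF, −78 °C) with acetyl chloride should give methyl (3Z)-2-acetyl-6-chloro-3-methylhex-3-enoate F5.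
   - NaH and ClP(O)(OEt)2 in Et2O at 0 °C should give the enol phosphate methyl (3Z)-6-chloro-2-{1-[(diethoxyphosphoryl)oxy]ethylidene}-3-methylhex-3-enoate F6.
   - Me2CuLi in Et2O (−78 → −40 °C) should replace the phosphate by methyl (addition–elimination) to give 9; both β-substituents are then methyl, so the enol geometry does not matter.

3. Step 10. The α-branched aldehyde may lose its configuration at C6' by enolisation under the amine base, its ring alkene may migrate into conjugation, and the hindered aldehyde may be olefinated slowly. The fallback avoids base while the aldehyde is present; it sets out from 13 and comes back at 14.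
   - Mukaiyama aldol addition of 2-(trimethylsilyloxy)propene with BF3·OEt2 in CH2Cl2 at −78 °C should give 4-hydroxy-4-[(1R)-2,6,6-trimethylcyclohex-2-en-1-yl]butan-2-one F7 (both carbinol epimers).
   - MsCl/Et3N in CH2Cl2 at 0 °C should give 3-oxo-1-[(1R)-2,6,6-trimethylcyclohex-2-en-1-yl]butyl methanesulfonate F8, which should eliminate in the same flask (E1cB) to the (E)-enone 14.

**Further compounds**

F1 | step 7 | methyl (1RS)-2,6,6-trimethylcyclohex-2-ene-1-carboxylate | CC1=CCCC(C)(C)C1C(=O)OC
F2 | step 7 | (1RS)-2,6,6-trimethylcyclohex-2-ene-1-carboxylic acid | CC1=CCCC(C)(C)C1C(=O)O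
F3 | step 7 | (1R)-1-phenylethan-1-aminium (1R)-2,6,6-trimethylcyclohex-2-ene-1-carboxylate | CC1=CCCC(C)(C)[C@H]1C(=O)[O-].C[C@H](c1ccccc1)[NH3+]
F4 | step 7 | (1R)-2,6,6-trimethylcyclohex-2-ene-1-carboxylic acid | CC1=CCCC(C)(C)[C@H]1C(=O)O
F5 | step 4 | methyl (3Z)-2-acetyl-6-chloro-3-methylhex-3-enoate | COC(=O)C(C(C)=O)/C(C)=C\CCCl
F6 | step 4 | methyl (3Z)-6-chloro-2-{1-[(diethoxyphosphoryl)oxy]ethylidene}-3-methylhex-3-enoate | COC(=O)C(=C(C)OP(=O)(OCC)OCC)/C(C)=C\CCCl
F7 | step 10 | 4-hydroxy-4-[(1R)-2,6,6-trimethylcyclohex-2-en-1-yl]butan-2-one | CC1=CCCC(C)(C)[C@H]1C(O)CC(C)=O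
F8 | step 10 | 3-oxo-1-[(1R)-2,6,6-trimethylcyclohex-2-en-1-yl]butyl methanesulfonate | CC1=CCCC(C)(C)[C@H]1C(OS(C)(=O)=O)CC(C)=O
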